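Take a closed flask and two stirred tanks, charge them as set out here, and read how L, E and J stand at the end or at the outlet.

| flask | D | time | remark |
|---|---|---|---|
| cedar | 0.40 M | 15 h | a closed flask charged with all of it at once and left for 15 h |
| maple | 0.40 M |  | one stirred flow tank at steady state, fed with the mixture as stated, mean residence time 15 h |
| oak | 0.40 M |  | a single well-mixed tank run continuously and read at steady state, 150 h in it on average |

    D ⇌ E (K1 = 0.45, k1 = 1.1 × 10⁻⁴ s⁻¹)
    D → Q (k2 = 8.1 × 10⁻⁶ s⁻¹)
    D ⇌ X (K3 = 0.71, k3 = 6.6 × 10⁻⁶ s⁻¹)
    Q ⇌ G (K4 = 0.83, k4 = 8.3 × 10⁻⁵ s⁻¹)
    X → L (k5 = 4.8 × 10⁻⁵ s⁻¹)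
    X → J (k6 = 1.4 × 10⁻⁵ s⁻¹)
    2 D → D2 (k7 = 9.4 × 10⁻⁸ M⁻¹ s⁻¹)

- percent here means D units held: one D2 counts as two
- for a step with 2 of a species take k times the square, and two of it per event
- the stated concentrations are those of everything mixed, before any reaction; amounts are the same in each set-up
- run time (cedar): 15 h

* the set-up with the highest share of L in all that became L or E or J, at the outlet or at the end ("none" if the first two lie within 2 percentage points) (cedar / maple / oak / none)
* share of L in all that became L or E or J, at the outlet or at the end, cedar
* share of L in all that became L or E or J, at the outlet or at the end, maple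
* share of L in all that became L or E or J, at the outlet or at the end, oak

Call kL and kJ the rate constants of X to L and of X to J. Both steps draw on the same X at every moment, so divide one rate by the other and time drops out, in any of these vessels. This gives the branch fraction (a selectivity) b, the part of what leaves X by these two steps that becomes L:

b = kL/(kL + kJ) = 77.4%

Write P = (L + J)/E. The share of L is then

share = b · P/(1 + P)

In a tank, divide the balances by D, which cancels. With kE and K for D to E, kX and KX for D to X, and τ the mean residence time:

E/D = kE τ/(1 + kE τ/K)

X/D = kX τ/(1 + (kX/KX + kL + kJ) τ)

P = (kL + kJ) τ · (X/D)/(E/D)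

Now ask which constants must be known well. Raise kJ by a factor 2 and b falls to 63.2%, so kL and kJ count in full. The constants of D to X and K act through P, which stands at 6.76 in oak, where a factor 2 on P moves P/(1 + P) from 87.1% to 93.1%. In maple P is 0.588, and the same factor moves P/(1 + P) from 37.0% to 54.0%, a larger step than in oak, so maple needs these constants known better. In oak kE barely counts, since kE τ/K is 132. The constants of D to Q, of Q with G and of the dimerisation stand nowhere in these lines.

My reckoning therefore gives 28.7% for maple and 67.4% for oak, which is more than in maple. Cedar has no steady state to divide by, so I leave it open beneath the ceiling b.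

The forecast names oak, with 32% for cedar, 28.7% for maple and 67.4% for oak, holding that “the share therefore depends mainly on how long material stays”.

The simulation gives oak, with 31.9% in cedar, 28.7% in maple and 67.4% in oak. Maple, run at 3 times its residence time, reads 51.2%. Divide these readings by b: L and J together make 41.2% of what became L, E or J in cedar, 37.1% in maple, and 66.1% in the longer maple run, which leaves 33.9% as E there.

All constants were set for the occasion; what happens was integrated by code.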